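## Retrosynthetic overview
1. The pyranone ring C of the 5,7-dihydroxyflavone half (unit 2) is cut at O1–C2 and C2–C3. This gives an aryl nitrile and unprotected 2,4,6-trihydroxyacetophenone, joined by a new polyanion–nitrile annulation.
2. The key bond is the diaryl ether C–O bond between O8 of the methylated flavone (unit 1) and the para carbon of the benzonitrile. It is made by SNAr of an 8-hydroxyflavone on 4-fluorobenzonitrile.
3. The C8–O bond comes from para-selective Elbs oxidation of 5-hydroxy-7,4'-dimethoxyflavone.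
4. That flavone is apigenin methylated at O7 and O4'.
5. Ring order: rings A, B and C of unit 1 are bought intact in apigenin. Ring B of unit 2 comes with the nitrile and ring A with the acetophenone. Ring C of unit 2 is the only ring formed, in the last step, and no protecting groups are used.

Assumption: the target has no stereocentre and its diaryl ether rotates freely, so it is achiral and there is no enantiomer to select.

## Route

Step 1
Reactants: 1 apigenin (5,7-dihydroxy-2-(4-hydroxyphenyl)-4H-chromen-4-one)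
Product: 2 5-hydroxy-7-methoxy-2-(4-methoxyphenyl)-4H-chromen-4-one
Conditions: MeI (2.2 equiv), K2CO3 (2.5 equiv), DMF, 25 °C, 16 h
Reagents that add atoms: iodomethane, CI
Why: Williamson O-methylation takes the two free, acidic phenols (7-OH and 4'-OH), while the 5-OH is hydrogen-bonded to the C4 carbonyl and stays free with a weak base and two equivalents of MeI.

Step 2
Reactants: 2 5-hydroxy-7-methoxy-2-(4-methoxyphenyl)-4H-chromen-4-one
Product: 4 5,8-dihydroxy-7-methoxy-2-(4-methoxyphenyl)-4H-chromen-4-one, via potassium flavon-8-yl sulfate 3 (not isolated)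
Conditions: K2S2O8 (1.2 equiv), KOH (5 equiv), H2O–pyridine, 15 °C, 24 h; HCl to pH 5, recovered 2 filtered off; conc. HCl, 90 °C, 45 min, N2
Reagents that add atoms: potassium peroxodisulfate, [K+].[K+].[O-]S(=O)(=O)OOS(=O)(=O)[O-]
Why: In this Elbs persulfate oxidation the 5-phenolate attacks a peroxide oxygen through its para carbon C8 (made more nucleophilic by the ortho 7-OMe and O1), and hot acid cleaves the S–O bond of sulfate 3; the reaction is established for 5-hydroxyflavones, with modest conversion and recyclable 2.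

Step 3
Reactants: 4 5,8-dihydroxy-7-methoxy-2-(4-methoxyphenyl)-4H-chromen-4-one; 5 4-fluorobenzonitrile
Product: 6 4-{[5-hydroxy-7-methoxy-2-(4-methoxyphenyl)-4-oxo-4H-chromen-8-yl]oxy}benzonitrile
Conditions: 5 (1.3 equiv), K2CO3 (1.1 equiv), degassed DMF, 100 °C, 10 h, Ar
Reagents that add atoms: none
Why: This is an SNAr through a cyano-stabilised Meisenheimer complex, in which one equivalent of base ionises only the 8-OH (the 5-OH is chelated and poorly nucleophilic), the unhindered C–F carbon accepts the doubly ortho-substituted phenoxide, and excluding oxygen keeps the hydroquinone from forming the 5,8-quinone.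

Step 4
Reactants: 6 4-{[5-hydroxy-7-methoxy-2-(4-methoxyphenyl)-4-oxo-4H-chromen-8-yl]oxy}benzonitrile; 7 1-(2,4,6-trihydroxyphenyl)ethan-1-one (dried)
Product: 10 8-[4-(5,7-dihydroxy-4-oxo-4H-chromen-2-yl)phenoxy]-5-hydroxy-7-methoxy-2-(4-methoxyphenyl)-4H-chromen-4-one, via tetralithio polyanion 8 (not isolated), via Z-enaminone 9 (not isolated)
Conditions: 7 (2.5 equiv), LiN(iPr)2 (10 equiv), THF–DMPU, −78 to −10 °C, 2 h; 6, −78 to 50 °C, 14 h; then AcOH–conc. HCl, THF distilled off, 95 °C, 2 h
Reagents that add atoms: none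
Why: Proposed new method: the enolate carbon of polyanion 8 is its most basic and only carbon-nucleophilic site (the three aryloxides are held in lithium aggregates), so it adds to the nitrile carbon of 6 in a Thorpe-type step; the N-lithio ketimine tautomerises at once to the chelated aza-enolate of vinylogous amide 9, which makes the addition irreversible and blocks a second one; in hot AcOH–HCl an ortho OH adds to the protonated enaminone carbon and ammonium leaves (addition–elimination, N exchanged for O), closing the pyranone C–O bond, and any hydrolysis of 9 to the 1,3-diketone cyclodehydrates to the same flavone; LiN(iPr)2 is used at exactly four equivalents per 7 because leftover LiN(SiMe3)2 would add to the aryl nitrile to give an amidine, and the excess polyanion takes up the 5-OH proton of 6; the closest known reaction types are aroylation of this same polyanion with aroyl chlorides followed by acid cyclodehydration, condensation of 1,3-diketone multiple anions with nitriles, and acid cyclisation of 2-hydroxyaryl enaminones to chromones.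

## Compound list
1 | apigenin, 5,7-dihydroxy-2-(4-hydroxyphenyl)-4H-chromen-4-one | O=c1cc(-c2ccc(O)cc2)oc2cc(O)cc(O)c12 | starting material
2 | 5-hydroxy-7-methoxy-2-(4-methoxyphenyl)-4H-chromen-4-one | COc1ccc(-c2cc(=O)c3c(O)cc(OC)cc3o2)cc1 | intermediate
3 | potassium 5-hydroxy-7-methoxy-2-(4-methoxyphenyl)-4-oxo-4H-chromen-8-yl sulfate | COc1ccc(-c2cc(=O)c3c(O)cc(OC)c(OS(=O)(=O)[O-])c3o2)cc1.[K+] | intermediate
4 | 5,8-dihydroxy-7-methoxy-2-(4-methoxyphenyl)-4H-chromen-4-one | COc1ccc(-c2cc(=O)c3c(O)cc(OC)c(O)c3o2)cc1 | intermediate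
5 | 4-fluorobenzonitrile | N#Cc1ccc(F)cc1 | starting material
6 | 4-{[5-hydroxy-7-methoxy-2-(4-methoxyphenyl)-4-oxo-4H-chromen-8-yl]oxy}benzonitrile | COc1ccc(-c2cc(=O)c3c(O)cc(OC)c(Oc4ccc(C#N)cc4)c3o2)cc1 | intermediate
7 | 1-(2,4,6-trihydroxyphenyl)ethan-1-one | CC(=O)c1c(O)cc(O)cc1O | starting material
8 | tetralithium 2-(1-oxidoethenyl)benzene-1,3,5-triolate | [Li+].[Li+].[Li+].[Li+].C=C([O-])c1c([O-])cc([O-])cc1[O-] | intermediate
9 | 8-{4-[(1Z)-1-amino-3-oxo-3-(2,4,6-trihydroxyphenyl)prop-1-en-1-yl]phenoxy}-5-hydroxy-7-methoxy-2-(4-methoxyphenyl)-4H-chromen-4-one | COc1ccc(-c2cc(=O)c3c(O)cc(OC)c(Oc4ccc(/C(N)=C/C(=O)c5c(O)cc(O)cc5O)cc4)c3o2)cc1 | intermediate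
10 | 8-[4-(5,7-dihydroxy-4-oxo-4H-chromen-2-yl)phenoxy]-5-hydroxy-7-methoxy-2-(4-methoxyphenyl)-4H-chromen-4-one | COc1ccc(-c2cc(=O)c3c(O)cc(OC)c(Oc4ccc(-c5cc(=O)c6c(O)cc(O)cc6o5)cc4)c3o2)cc1 | target

## Step count and risks
Total steps: 4. Longest linear sequence: 4 (1 → 2 → 4 → 6 → 10).

**Step 4 (new annulation).**
- Risk: the aryloxy-substituted nitrile is electron-rich and the polyanion is poorly soluble, so the addition may stall.
- Fallback (known chemistry only): it sets out from 6 and comes back at 10.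
- A Blaise reaction of 6 (Zn, ethyl bromoacetate added slowly, THF, reflux) gives ethyl (2Z)-3-amino-3-(4-{[5-hydroxy-7-methoxy-2-(4-methoxyphenyl)-4-oxo-4H-chromen-8-yl]oxy}phenyl)prop-2-enoate F1.
- Stirring with 1 M HCl hydrolyses it to ethyl 3-(4-{[5-hydroxy-7-methoxy-2-(4-methoxyphenyl)-4-oxo-4H-chromen-8-yl]oxy}phenyl)-3-oxopropanoate F2.
- F2 is then heated with phloroglucinol (2 equiv) in diphenyl ether at 240 °C under microwave heating. This is the established protecting-group-free thermal cyclocondensation of aroylacetates with phloroglucinol, and it gives 10.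

**Step 2 (Elbs oxidation).**
- Risk: conversion is typically 25–40 % and the aqueous work-up is laborious.
- Fallback: it sets out from 2 and comes back at 4, replacing phenolate oxidation by halogenation and catalytic hydroxylation.
- MeI, K2CO3, DMF, 60 °C gives 5,7-dimethoxy-2-(4-methoxyphenyl)-4H-chromen-4-one F3.
- N-iodosuccinimide with CF3CO2H in MeCN iodinates the fully etherified ring A at C8, giving 8-iodo-5,7-dimethoxy-2-(4-methoxyphenyl)-4H-chromen-4-one F4.
- Cu(acac)2 with N,N'-bis(4-hydroxy-2,6-dimethylphenyl)oxalamide and LiOH in DMSO–H2O at 60 °C gives 8-hydroxy-5,7-dimethoxy-2-(4-methoxyphenyl)-4H-chromen-4-one F5.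
- BCl3 in CH2Cl2 (−78 to 0 °C) removes only the carbonyl-chelated 5-O-methyl group to give 4.

**Step 3 (SNAr on an air-sensitive hydroquinone).**
- Risk: the phenoxide may oxidise to the quinone or arylate partly at O5 at 100 °C.
- Fallback: it sets out from 4 and comes back at 6, replacing thermal addition–elimination by room-temperature ligand coupling on trivalent iodine.
- (4-Cyanophenyl)(2,4,6-trimethoxyphenyl)iodonium 4-toluenesulfonate F6 is made in one pot from 4-iodobenzonitrile, mCPBA, TsOH·H2O and 1,3,5-trimethoxybenzene in MeCN.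
- F6 is stirred with 4 and K2CO3 in MeCN at 25 °C under Ar. The electron-poor cyanophenyl group is transferred to O8.

## Further compounds
F1 | step 4 | ethyl (2Z)-3-amino-3-(4-{[5-hydroxy-7-methoxy-2-(4-methoxyphenyl)-4-oxo-4H-chromen-8-yl]oxy}phenyl)prop-2-enoate | CCOC(=O)/C=C(\N)c1ccc(Oc2c(OC)cc(O)c3c(=O)cc(-c4ccc(OC)cc4)oc23)cc1
F2 | step 4 | ethyl 3-(4-{[5-hydroxy-7-methoxy-2-(4-methoxyphenyl)-4-oxo-4H-chromen-8-yl]oxy}phenyl)-3-oxopropanoate | CCOC(=O)CC(=O)c1ccc(Oc2c(OC)cc(O)c3c(=O)cc(-c4ccc(OC)cc4)oc23)cc1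
F3 | step 2 | 5,7-dimethoxy-2-(4-methoxyphenyl)-4H-chromen-4-one | COc1ccc(-c2cc(=O)c3c(OC)cc(OC)cc3o2)cc1
F4 | step 2 | 8-iodo-5,7-dimethoxy-2-(4-methoxyphenyl)-4H-chromen-4-one | COc1ccc(-c2cc(=O)c3c(OC)cc(OC)c(I)c3o2)cc1
F5 | step 2 | 8-hydroxy-5,7-dimethoxy-2-(4-methoxyphenyl)-4H-chromen-4-one | COc1ccc(-c2cc(=O)c3c(OC)cc(OC)c(O)c3o2)cc1
F6 | step 3 | (4-cyanophenyl)(2,4,6-trimethoxyphenyl)iodonium 4-toluenesulfonate | N#Cc1ccc([I+]c2c(OC)cc(OC)cc2OC)cc1.Cc1ccc(S(=O)(=O)[O-])cc1
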